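**Plan**

- Retrosynthesis (1-benzoxepine numbering on the left, azulene numbering on the right): the azulene C7 carbinol goes back to an enone and the acetate to the free oxepanol. The bond between the ethylene linker and azulene C5 is cut into an alkyl organometallic and a vinylogous ester. In the left half the methyl–C7 bond is cut, then in one operation the O1–C2 ether bond and the C5a–C6 ring bond. In the right half the cycloheptanedione is cut back by two carbons to a bicyclo[3.3.0]octanone obtained by cyclocarbonylation of an enyne.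
- Forward: geranylacetone → bis-epoxide → (Z)-enol silane → oxepane and cyclohexanone closed together → methyl carbinol → iodide. Geraniol → (R)-dehydrolinalool → cyclopentenone annulation → ring-fusion alkene → cis-bicyclic ketone → seven-membered 1,3-dione → enol ether. The fragments are then joined, acetylated and reduced.
- Enabling feature: the trans-fused 2,2-dimethyloxepane/cyclohexane. Its ring oxygen joins the CMe2 carbon to the fusion CH (C9a) next to the methyl-bearing quaternary C5a, and the oxygenated C3 sits beside CMe2. This is what remains when two trisubstituted epoxides of a geranyl chain are opened one after the other, each at its tertiary carbon.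
- Stereochemistry: C3, C5a and C9a come from ketone-catalysed asymmetric epoxidation, C6 from the (Z)-enol silane in a chair, and C7 from equatorial methyl addition. Azulene C1 comes from a Sharpless epoxide, C3a/C8a from hydroxyl-directed hydrogenation, and C7 from a CBS reduction.

Key step: step 5

Remark: the D-fructose-derived epoxidation ketone is taken to give the (R)-configured oxirane carbons, which is the sense the (3R) acetoxy carbon of the target requires; (4-methoxybenzyloxy)acetaldehyde is treated as a purchasable aldehyde.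

**Route**

Step 1
Reactants: 1 geranylacetone
Product: 2 (5R,6R,9R)-5,6:9,10-diepoxy-6,10-dimethylundecan-2-one
Conditions: Shi ketone (D-fructose-derived, 0.6 equiv), Oxone, K2CO3, Bu4NHSO4, MeCN–DMM–aq. borate buffer (pH 10.5), 0 °C
Reagents that add atoms: Oxone (potassium peroxymonosulfate), [K+].[O-]S(=O)(=O)OO
Why: Shi asymmetric epoxidation: the dioxirane of the ketone epoxidises both electron-rich trisubstituted alkenes through a spiro transition state and should give the (R)-configured oxirane carbons at C5/C6 and C9, while the buffered pH keeps Baeyer–Villiger oxidation of the methyl ketone slow.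

Step 2
Reactants: 2 diepoxy ketone; 3 (4-methoxybenzyloxy)acetaldehyde
Product: 4 (7R,8R,11R)-7,8:11,12-diepoxy-2-hydroxy-1-(4-methoxybenzyloxy)-8,12-dimethyltridecan-4-one (both C2 epimers)
Conditions: LDA, THF, −78 °C; then 3, −78 °C
Reagents that add atoms: none
Why: Kinetic lithium enolate formation on the methyl side and aldol addition to the α-alkoxy aldehyde; the epoxides are inert to LDA at −78 °C and the new carbinol centre is removed in step 3.

Step 3
Reactants: 4 aldol adduct
Product: 6 (2E,7R,8R,11R)-7,8:11,12-diepoxy-1-(4-methoxybenzyloxy)-8,12-dimethyltridec-2-en-4-one, via mesylate 5 (not isolated)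
Conditions: MsCl, Et3N, CH2Cl2, 0 °C → rt
Reagents that add atoms: none
Why: Mesylation and E1cB elimination of the β-mesyloxy ketone with triethylamine should give the conjugated (E)-enone.

Step 4
Reactants: 6 enone
Product: 7 (3Z,7R,8R,11R)-7,8:11,12-diepoxy-1-(4-methoxybenzyloxy)-8,12-dimethyl-4-(triethylsilyloxy)tridec-3-ene
Conditions: Et3SiH, (Ph3P)3RhCl (2 mol %), THF, 50 °C
Reagents that add atoms: triethylsilane, CC[SiH](CC)CC
Why: Rhodium-catalysed 1,4-hydrosilylation of the enone in its s-cis conformation places silicon on oxygen and hydrogen on the β-carbon, which fixes the regiochemistry of the enol silane and gives the (Z)-isomer; epoxides and the PMB ether are untouched.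

Step 5
Reactants: 7 bis-epoxide (Z)-triethylsilyl enol ether
Product: 9 (3R,5aR,6R,9aR)-6-[2-(4-methoxybenzyloxy)ethyl]-2,2,5a-trimethyl-3-(triethylsilyloxy)octahydro-1-benzoxepin-7(2H)-one, via epoxonium triflate 8 (not isolated)
Conditions: Et3SiOTf (0.2 equiv), 2,6-di-tert-butyl-4-methylpyridine, CH2Cl2, −78 °C
Reagents that add atoms: none
Why: Silylation of the terminal epoxide oxygen makes its CMe2 carbon electrophilic, the oxygen of the neighbouring epoxide opens it there to give the fused epoxonium ion 8, and the enol silane then attacks the methyl-bearing carbon of 8 with inversion, releasing Et3SiOTf to carry the chain. The closest known reaction type is the silyl-triflate-promoted tandem oxa- and carbacyclisation of polyepoxides that end in an enol silane (an epoxide-initiated Mukaiyama-type alkylation). The ether ring closes by endo opening of the terminal epoxide at its tertiary carbon and, once the C5a–O bond of 8 is cut, is the seven-membered oxepane (7-endo with respect to the surviving C9a–O–C2 bridge); the carbocycle closes 6-endo at the tertiary epoxonium carbon with the enol double bond inside the ring. C5a is set by backside attack on the (R,R)-epoxide, hence the trans ring fusion with C9a, whose configuration like that of C3 is carried over from the epoxides; C6 is set by the (Z)-enol geometry in a chair transition state that places the PMB-oxyethyl arm equatorial. The step needs the terminal rather than the internal epoxide to be engaged first and carbon rather than oxygen attack by the enol silane; both trisubstituted epoxides open only at their tertiary carbons, the internal oxygen sits in reach of the terminal CMe2 carbon, and low temperature with the hindered pyridine base suppresses proton-mediated openings and loss of the enol silane.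

Step 6
Reactants: 9 bicyclic ketone
Product: 10 (3R,5aR,6R,7S,9aR)-6-[2-(4-methoxybenzyloxy)ethyl]-2,2,5a,7-tetramethyl-3-(triethylsilyloxy)decahydro-1-benzoxepin-7-ol
Conditions: MeMgBr, CeCl3, THF, −78 → 0 °C
Reagents that add atoms: methylmagnesium bromide, C[Mg]Br
Why: 1,2-Addition of the weakly basic methylcerium reagent (no epimerisation at C6): the axial trajectory is blocked by the syn-axial C5a methyl group, so attack from the equatorial side should give the axial C7 hydroxyl with the new methyl group equatorial.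

Step 7
Reactants: 10 tertiary alcohol
Product: 11 (3R,5aR,6R,7S,9aR)-6-[2-(4-methoxybenzyloxy)ethyl]-2,2,5a,7-tetramethyl-3,7-bis(triethylsilyloxy)decahydro-1-benzoxepine
Conditions: Et3SiOTf, 2,6-lutidine, CH2Cl2, −78 → 0 °C
Reagents that add atoms: triethylsilyl trifluoromethanesulfonate, CC[Si](CC)(CC)OS(=O)(=O)C(F)(F)F
Why: Silyl triflate silylation of the hindered tertiary alcohol; a triethylsilyl rather than trimethylsilyl ether is chosen so that no silyl shift from oxygen to carbon occurs at the organolithium stage, and it still falls to HF in step 20.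

Step 8
Reactants: 11 PMB ether
Product: 12 2-[(3R,5aR,6R,7S,9aR)-2,2,5a,7-tetramethyl-3,7-bis(triethylsilyloxy)decahydro-1-benzoxepin-6-yl]ethanol
Conditions: DDQ, CH2Cl2–pH 7 buffer, 0 °C
Reagents that add atoms: none
Why: Oxidative cleavage of the 4-methoxybenzyl ether by DDQ (hydride abstraction, then hydrolysis of the oxocarbenium ion); the silyl ethers survive the buffered medium.

Step 9
Reactants: 12 primary alcohol
Product: 13 (3R,5aR,6R,7S,9aR)-6-(2-iodoethyl)-2,2,5a,7-tetramethyl-3,7-bis(triethylsilyloxy)decahydro-1-benzoxepine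
Conditions: I2, PPh3, imidazole, CH2Cl2, 0 °C → rt
Reagents that add atoms: iodine, II
Why: Appel-type iodination of the primary alcohol by SN2 displacement of the oxyphosphonium ion.

Step 10
Reactants: 14 geraniol
Product: 15 (2R,3R)-2,3-epoxygeraniol
Conditions: Ti(Oi-Pr)4 (cat.), D-(−)-diethyl tartrate (cat.), t-BuOOH, 4 Å MS, CH2Cl2, −20 °C
Reagents that add atoms: tert-butyl hydroperoxide, CC(C)(C)OO
Why: Sharpless asymmetric epoxidation: with D-(−)-tartrate the allylic alkene of the (E)-allylic alcohol is epoxidised from the face that gives the (2R,3R)-epoxy alcohol, and the remote trisubstituted alkene is left alone.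

Step 11
Reactants: 15 epoxy alcohol
Product: 16 (2S,3R)-2-(chloromethyl)-3-methyl-3-(4-methylpent-3-enyl)oxirane
Conditions: PPh3, CCl4, NaHCO3, reflux
Reagents that add atoms: tetrachloromethane, ClC(Cl)(Cl)Cl
Why: Appel chlorination of the primary alcohol under buffered conditions that leave the epoxide closed.

Step 12
Reactants: 16 epoxy chloride
Product: 17 (R)-dehydrolinalool [(3R)-3,7-dimethyloct-6-en-1-yn-3-ol]
Conditions: n-BuLi (3.2 equiv), THF, −40 °C
Reagents that add atoms: none
Why: Base-induced double elimination of the 2,3-epoxy chloride (deprotonation next to chlorine with epoxide opening, then dehydrochlorination) gives the tertiary propargylic alcohol; the C–O bond of the carbinol carbon is never broken, so its configuration is that of the epoxide C3.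

Step 13
Reactants: 17 (R)-dehydrolinalool
Product: 19 (8R)-8-hydroxy-4,4,8-trimethylbicyclo[3.3.0]oct-1-en-3-one (C5 epimers), via dicobalt hexacarbonyl alkyne complex 18 (not isolated)
Conditions: Co2(CO)8, CH2Cl2, rt; then N-methylmorpholine N-oxide, 0 °C → rt
Reagents that add atoms: dicobalt octacarbonyl (supplies CO), [Co].[Co].[C-]#[O+].[C-]#[O+].[C-]#[O+].[C-]#[O+].[C-]#[O+].[C-]#[O+].[C-]#[O+].[C-]#[O+]
Why: Intramolecular Pauson–Khand reaction of the 1,6-enyne (alkyne complexation, alkene insertion, CO insertion, reductive elimination) closes the cyclopentane and the cyclopentenone and places the carbonyl next to the gem-dimethyl carbon; the configuration of the new ring-fusion carbon is of no consequence because it is erased in step 14.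

Step 14
Reactants: 19 conjugated enone
Product: 20 (2R)-2-hydroxy-2,6,6-trimethylbicyclo[3.3.0]oct-1(5)-en-7-one
Conditions: KOt-Bu, t-BuOH–THF, rt; then cold aq. AcOH
Reagents that add atoms: none
Why: γ-Deprotonation (the α′-carbon is quaternary) gives the extended dienolate, and its kinetic protonation at the α-carbon deconjugates the enone and moves the double bond to the ring fusion.

Step 15
Reactants: 20 β,γ-unsaturated ketone
Product: 21 (1R,5R,8R)-8-hydroxy-4,4,8-trimethylbicyclo[3.3.0]octan-3-one (cis-fused; both ring-fusion H cis to OH)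
Conditions: H2 (1 atm), [Ir(cod)(PCy3)(py)]PF6 (10 mol %), CH2Cl2, rt
Reagents that add atoms: none
Why: Hydroxyl-directed hydrogenation with Crabtree's catalyst: the tertiary allylic hydroxyl binds iridium and both hydrogens are delivered to the tetrasubstituted alkene from its face, which sets the two ring-fusion carbons (later azulene C8a and C3a) cis to the hydroxyl and cis to each other.

Step 16
Reactants: 21 hydroxy ketone
Product: 23 cis-fused 8-(tert-butyldimethylsilyloxy)-4,4,8-trimethyl-3-(triethylsilyloxy)bicyclo[3.3.0]oct-2-ene (configuration as in 21), via silyl ether ketone 22 (not isolated)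
Conditions: TBSOTf, 2,6-lutidine, CH2Cl2, −78 → 0 °C; then Et3SiOTf, Et3N, 0 °C
Reagents that add atoms: tert-butyldimethylsilyl trifluoromethanesulfonate, CC(C)(C)[Si](C)(C)OS(=O)(=O)C(F)(F)F; triethylsilyl trifluoromethanesulfonate, CC[Si](CC)(CC)OS(=O)(=O)C(F)(F)F
Why: The silyl triflate with a weak base silylates the tertiary alcohol, and the second triflate with triethylamine converts the ketone into its enol silane, which can only form toward CH2 because the other α-carbon is quaternary.

Step 17
Reactants: 23 enol silane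
Product: 24 tricyclic 2-chloro-2-methylcyclobutanone fused across the former enol double bond (mixture at the three new centres)
Conditions: 2-chloropropanoyl chloride, Et3N, hexane, rt → 50 °C (slow addition)
Reagents that add atoms: 2-chloropropanoyl chloride, CC(Cl)C(Cl)=O
Why: [2+2] cycloaddition of chloro(methyl)ketene, generated in situ by dehydrochlorination of the acid chloride, with the electron-rich enol silane; the ketene carbonyl carbon bonds to the nucleophilic β-carbon, and the three new stereocentres are removed in step 18.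

Step 18
Reactants: 24 chlorocyclobutanone
Product: 26 (1R,3aR,8aR)-1-(tert-butyldimethylsilyloxy)-1,4,4,6-tetramethyloctahydroazulene-5,7-dione, via dechlorinated cyclobutanone 25 (not isolated)
Conditions: Zn, AcOH, THF–H2O, rt; then Bu4NF, THF, 0 °C
Reagents that add atoms: none
Why: Zinc reduces the α-chloro ketone, and fluoride cleavage of the strained tertiary triethylsilyl ether triggers retro-aldol scission of the ring-fusion bond of the β-oxido cyclobutanone, a two-carbon ring expansion to the 2-methylcycloheptane-1,3-dione; the tertiary TBS ether should survive fluoride at 0 °C.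

Step 19
Reactants: 26 dione
Product: 27 (1R,3aR,8aR)-1-(tert-butyldimethylsilyloxy)-7-isobutoxy-1,4,4,6-tetramethyl-2,3,3a,4,8,8a-hexahydroazulen-5(1H)-one
Conditions: i-BuOH, PPTS (cat.), toluene, reflux (Dean–Stark)
Reagents that add atoms: 2-methylpropan-1-ol, CC(C)CO
Why: Acid-catalysed enol etherification of the 1,3-dione under equilibrating conditions should place the isobutoxy group on the carbonyl carbon next to CH2, away from the gem-dimethyl carbon, as with other 4,4-disubstituted 1,3-diones.

Step 20
Reactants: 13 iodide; 27 vinylogous ester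
Product: 31 (1R,3aR,8aR)-5-{2-[(3R,5aR,6R,7S,9aR)-3,7-dihydroxy-2,2,5a,7-tetramethyldecahydro-1-benzoxepin-6-yl]ethyl}-1-hydroxy-1,4,4,6-tetramethyl-2,3,3a,4,8,8a-hexahydroazulen-7(1H)-one, via alkyllithium 28 (not isolated), via alkylcerium dichloride 29 (not isolated), via tertiary carbinol 30 (not isolated)
Conditions: 13, t-BuLi (2 equiv), Et2O, −78 °C; CeCl3, THF, −78 °C; then 27, −78 → 0 °C; then 48% aq. HF, MeCN, rt
Reagents that add atoms: water, O
Why: Stork–Danheiser sequence: iodine–lithium exchange, transmetalation to the weakly basic organocerium reagent and 1,2-addition to the hindered carbonyl group of the vinylogous ester, after which aqueous HF hydrolyses the enol ether with loss of the tertiary hydroxyl to give the transposed enone and removes all three silyl ethers; no stereocentre is created.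

Step 21
Reactants: 31 enone triol
Product: 32 3-O-acetate of 31
Conditions: Ac2O, pyridine, DMAP (cat.), CH2Cl2, 0 °C
Reagents that add atoms: acetic anhydride, CC(=O)OC(C)=O
Why: Acylation with acetic anhydride and pyridine is selective for the single secondary hydroxyl; the two tertiary alcohols do not react under these conditions.

Step 22
Reactants: 32 enone acetate
Product: 33 target, (3R,5aR,6R,7S,9aR)-6-{2-[(1R,3aR,7R,8aR)-1,7-dihydroxy-1,4,4,6-tetramethyl-1,2,3,3a,4,7,8,8a-octahydroazulen-5-yl]ethyl}-7-hydroxy-2,2,5a,7-tetramethyldecahydro-1-benzoxepin-3-yl acetate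
Conditions: (S)-Me-CBS oxazaborolidine, BH3·SMe2, THF, −30 °C
Reagents that add atoms: none
Why: CBS reduction: with the (S)-oxazaborolidine, and the α-methyl alkenyl carbon C6 acting as the large group against CH2 (C8) as the small one, hydride should be delivered to the face that gives the (7R)-allylic alcohol; the acetate and the tetrasubstituted alkene are not touched and the tertiary hydroxyls only consume borane.

**Compound list**

1 | geranylacetone, (E)-6,10-dimethylundeca-5,9-dien-2-one | CC(C)=CCC/C(C)=C/CCC(C)=O | starting material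
2 | (5R,6R,9R)-5,6:9,10-diepoxy-6,10-dimethylundecan-2-one | CC1(C)O[C@@H]1CC[C@@]2(C)O[C@@H]2CCC(C)=O | intermediate
3 | (4-methoxybenzyloxy)acetaldehyde | O=CCOCc1ccc(OC)cc1 | starting material
4 | (7R,8R,11R)-7,8:11,12-diepoxy-2-hydroxy-1-(4-methoxybenzyloxy)-8,12-dimethyltridecan-4-one, C2 epimers | CC1(C)O[C@@H]1CC[C@@]2(C)O[C@@H]2CCC(=O)CC(O)COCc3ccc(OC)cc3 | intermediate
5 | C2 methanesulfonate of 4 (not isolated) | CC1(C)O[C@@H]1CC[C@@]2(C)O[C@@H]2CCC(=O)CC(OS(C)(=O)=O)COCc3ccc(OC)cc3 | intermediate
6 | (2E,7R,8R,11R)-7,8:11,12-diepoxy-1-(4-methoxybenzyloxy)-8,12-dimethyltridec-2-en-4-one | CC1(C)O[C@@H]1CC[C@@]2(C)O[C@@H]2CCC(=O)/C=C/COCc3ccc(OC)cc3 | intermediate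
7 | bis-epoxide (Z)-triethylsilyl enol ether, (3Z,7R,8R,11R)-7,8:11,12-diepoxy-1-(4-methoxybenzyloxy)-8,12-dimethyl-4-(triethylsilyloxy)tridec-3-ene | CC1(C)O[C@@H]1CC[C@@]2(C)O[C@@H]2CC/C(O[Si](CC)(CC)CC)=C/CCOCc3ccc(OC)cc3 | intermediate
8 | bicyclic epoxonium triflate: oxonium oxygen bonded to CMe2, to the methyl-bearing carbon and to the adjacent CH (not isolated) | CC[Si](CC)(CC)O[C@@H]1CC[C@@]2(C)[O+](C1(C)C)[C@@H]2CC/C(O[Si](CC)(CC)CC)=C/CCOCc3ccc(OC)cc3.[O-]S(=O)(=O)C(F)(F)F | intermediate
9 | (3R,5aR,6R,9aR)-6-[2-(4-methoxybenzyloxy)ethyl]-2,2,5a-trimethyl-3-(triethylsilyloxy)octahydro-1-benzoxepin-7(2H)-one, trans-fused, arm equatorial | CC[Si](CC)(CC)O[C@@H]1CC[C@]2(C)[C@@H](CCOCc3ccc(OC)cc3)C(=O)CC[C@H]2OC1(C)C | intermediate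
10 | (3R,5aR,6R,7S,9aR)-6-[2-(4-methoxybenzyloxy)ethyl]-2,2,5a,7-tetramethyl-3-(triethylsilyloxy)decahydro-1-benzoxepin-7-ol, axial OH | CC[Si](CC)(CC)O[C@@H]1CC[C@]2(C)[C@@H](CCOCc3ccc(OC)cc3)[C@@](C)(O)CC[C@H]2OC1(C)C | intermediate
11 | 3,7-bis(triethylsilyl) ether of the PMB-protected diol | CC[Si](CC)(CC)O[C@@H]1CC[C@]2(C)[C@@H](CCOCc3ccc(OC)cc3)[C@@](C)(O[Si](CC)(CC)CC)CC[C@H]2OC1(C)C | intermediate
12 | 2-[(3R,5aR,6R,7S,9aR)-2,2,5a,7-tetramethyl-3,7-bis(triethylsilyloxy)decahydro-1-benzoxepin-6-yl]ethanol | CC[Si](CC)(CC)O[C@@H]1CC[C@]2(C)[C@@H](CCO)[C@@](C)(O[Si](CC)(CC)CC)CC[C@H]2OC1(C)C | intermediate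
13 | (3R,5aR,6R,7S,9aR)-6-(2-iodoethyl)-2,2,5a,7-tetramethyl-3,7-bis(triethylsilyloxy)decahydro-1-benzoxepine | CC[Si](CC)(CC)O[C@@H]1CC[C@]2(C)[C@@H](CCI)[C@@](C)(O[Si](CC)(CC)CC)CC[C@H]2OC1(C)C | intermediate
14 | geraniol | CC(C)=CCC/C(C)=C/CO | starting material
15 | (2R,3R)-2,3-epoxygeraniol | OC[C@H]1O[C@]1(C)CCC=C(C)C | intermediate
16 | (2S,3R)-2-(chloromethyl)-3-methyl-3-(4-methylpent-3-enyl)oxirane | ClC[C@H]1O[C@]1(C)CCC=C(C)C | intermediate
17 | (R)-dehydrolinalool, (3R)-3,7-dimethyloct-6-en-1-yn-3-ol | C#C[C@](C)(O)CCC=C(C)C | intermediate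
18 | hexacarbonyldicobalt complex of the alkyne of 17 (not isolated) | C#C[C@](C)(O)CCC=C(C)C.[Co].[Co].[C-]#[O+].[C-]#[O+].[C-]#[O+].[C-]#[O+].[C-]#[O+].[C-]#[O+] | intermediate
19 | (8R)-8-hydroxy-4,4,8-trimethylbicyclo[3.3.0]oct-1-en-3-one, C5 epimers | O=C1C=C2[C@](C)(O)CCC2C1(C)C | intermediate
20 | (2R)-2-hydroxy-2,6,6-trimethylbicyclo[3.3.0]oct-1(5)-en-7-one | O=C1CC2=C(CC[C@@]2(C)O)C1(C)C | intermediate
21 | (1R,5R,8R)-8-hydroxy-4,4,8-trimethylbicyclo[3.3.0]octan-3-one, cis-fused, ring-fusion H cis to OH | O=C1C[C@H]2[C@](C)(O)CC[C@H]2C1(C)C | intermediate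
22 | tert-butyldimethylsilyl ether of 21 (not isolated) | O=C1C[C@H]2[C@](C)(O[Si](C)(C)C(C)(C)C)CC[C@H]2C1(C)C | intermediate
23 | cis-fused 8-(tert-butyldimethylsilyloxy)-4,4,8-trimethyl-3-(triethylsilyloxy)bicyclo[3.3.0]oct-2-ene | CC[Si](CC)(CC)OC1=C[C@H]2[C@](C)(O[Si](C)(C)C(C)(C)C)CC[C@H]2C1(C)C | intermediate
24 | tricyclic 2-chloro-2-methylcyclobutanone carrying the triethylsilyloxy group on the ring-fusion carbon next to CMe2 | CC[Si](CC)(CC)OC12C(C)(Cl)C(=O)C1[C@H]3[C@](C)(O[Si](C)(C)C(C)(C)C)CC[C@H]3C2(C)C | intermediate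
25 | dechlorinated 2-methylcyclobutanone (not isolated) | CC[Si](CC)(CC)OC12C(C)C(=O)C1[C@H]3[C@](C)(O[Si](C)(C)C(C)(C)C)CC[C@H]3C2(C)C | intermediate
26 | (1R,3aR,8aR)-1-(tert-butyldimethylsilyloxy)-1,4,4,6-tetramethyloctahydroazulene-5,7-dione | O=C1C(C)C(=O)C[C@@H]2[C@@H](CC[C@@]2(C)O[Si](C)(C)C(C)(C)C)C1(C)C | intermediate
27 | (1R,3aR,8aR)-1-(tert-butyldimethylsilyloxy)-7-isobutoxy-1,4,4,6-tetramethyl-2,3,3a,4,8,8a-hexahydroazulen-5(1H)-one | O=C1C(C)=C(OCC(C)C)C[C@@H]2[C@@H](CC[C@@]2(C)O[Si](C)(C)C(C)(C)C)C1(C)C | intermediate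
28 | alkyllithium from 13 (not isolated) | CC[Si](CC)(CC)O[C@@H]1CC[C@]2(C)[C@@H](CC[Li])[C@@](C)(O[Si](CC)(CC)CC)CC[C@H]2OC1(C)C | intermediate
29 | alkylcerium dichloride from 28 (not isolated) | CC[Si](CC)(CC)O[C@@H]1CC[C@]2(C)[C@@H](CC[Ce](Cl)Cl)[C@@](C)(O[Si](CC)(CC)CC)CC[C@H]2OC1(C)C | intermediate
30 | tertiary carbinol from 1,2-addition to 27 (not isolated; C5 of the azulene unspecified) | CC[Si](CC)(CC)O[C@@H]1CC[C@]2(C)[C@@H](CCC3(O)C(C)=C(OCC(C)C)C[C@@H]4[C@@H](CC[C@@]4(C)O[Si](C)(C)C(C)(C)C)C3(C)C)[C@@](C)(O[Si](CC)(CC)CC)CC[C@H]2OC1(C)C | intermediate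
31 | enone triol (name as on the Product line of step 20) | O[C@@H]1CC[C@]2(C)[C@@H](CCC3=C(C)C(=O)C[C@@H]4[C@@H](CC[C@@]4(C)O)C3(C)C)[C@@](C)(O)CC[C@H]2OC1(C)C | intermediate
32 | 3-O-acetate of 31 | CC(=O)O[C@@H]1CC[C@]2(C)[C@@H](CCC3=C(C)C(=O)C[C@@H]4[C@@H](CC[C@@]4(C)O)C3(C)C)[C@@](C)(O)CC[C@H]2OC1(C)C | intermediate
33 | CNP0157376.1 (name as on the Product line of step 22) | CC(=O)O[C@@H]1CC[C@]2(C)[C@@H](CCC3=C(C)[C@H](O)C[C@@H]4[C@@H](CC[C@@]4(C)O)C3(C)C)[C@@](C)(O)CC[C@H]2OC1(C)C | target

**Step count and risks**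

Total: 22 steps. Longest linear sequence: 13 steps (steps 10–22 from geraniol); the geranylacetone branch is 12 (steps 1–9 and 20–22).

Steps most likely to fail:

1. Step 20. Addition of the alkylcerium reagent to a carbonyl group shielded on one side by the gem-dimethyl carbon and on the other by the methyl-bearing enol-ether carbon may be slower than γ-deprotonation of 27 or protonation of the organometallic, so that the iodide is used up without forming the bond. The fallback replaces carbonyl addition by cross-coupling. It sets out from 27 and 13. γ-Deprotonation of 27 (KHMDS, THF, −78 °C) and O-sulfonylation with N-phenyltriflimide should give the 2-isobutoxy dienyl triflate F1. The iodide 13 is converted by t-BuLi and B-methoxy-9-BBN into the B-alkyl-9-BBN borane F2. B-alkyl Suzuki–Miyaura coupling of F1 with F2 (Pd(dppf)Cl2, AsPh3, K3PO4, DMF–THF–H2O) would give the dienol ether F3. Aqueous HF in MeCN then hydrolyses the enol ether and removes the silyl groups, which returns to 31.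

2. Step 13. Insertion of the trisubstituted, gem-dimethyl-terminated alkene into the cobalt–alkyne complex may be too slow, so that decomplexation and reduction of the alkyne take over. The fallback moves the gem-dimethyl group to a later alkylation. It sets out from 17. Ozonolysis (O3, CH2Cl2–MeOH, −78 °C; Me2S) would cut the trisubstituted alkene selectively and give the hydroxy aldehyde F4 (in equilibrium with its lactol). Methylenation (Ph3P=CH2, excess, THF) gives the terminal enyne F5. Its Pauson–Khand reaction under the same cobalt conditions is the standard case and should give the bicyclic enone F6. Two successive α′-methylations (LDA, MeI, THF, −78 °C), passing through the monomethyl ketone F7, install the gem-dimethyl group and return to 19.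

3. Step 17. Cycloaddition at an enol silane whose oxygen-bearing carbon is flanked by a quaternary centre may be outpaced by ketene oligomerisation, or stop at open-chain C-acylation. The fallback uses a more electrophilic ketene and brings in the methyl group afterwards. It sets out from 23. Dichloroketene (Cl3CCOCl, Zn–Cu, Et2O) should give the dichlorocyclobutanone F8. Zinc in acetic acid gives the dechlorinated cyclobutanone F9, and fluoride-triggered ring expansion gives the dione F10 that lacks the C6 methyl group. C-Methylation (MeI, K2CO3, acetone) returns to 26.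

Further compounds
F1 | step 20 | (1R,3aR,8aS)-1-(tert-butyldimethylsilyloxy)-7-isobutoxy-1,4,4,6-tetramethyl-1,2,3,3a,4,8a-hexahydroazulen-5-yl trifluoromethanesulfonate | O=S(=O)(OC1=C(C)C(OCC(C)C)=C[C@@H]2[C@@H](CC[C@@]2(C)O[Si](C)(C)C(C)(C)C)C1(C)C)C(F)(F)F
F2 | step 20 | B-alkyl-9-BBN borane from 13 | CC[Si](CC)(CC)O[C@@H]1CC[C@]2(C)[C@@H](CCB3C4CCCC3CCC4)[C@@](C)(O[Si](CC)(CC)CC)CC[C@H]2OC1(C)C
F3 | step 20 | coupled dienol ether, fully silylated | CC[Si](CC)(CC)O[C@@H]1CC[C@]2(C)[C@@H](CCC3=C(C)C(OCC(C)C)=C[C@@H]4[C@@H](CC[C@@]4(C)O[Si](C)(C)C(C)(C)C)C3(C)C)[C@@](C)(O[Si](CC)(CC)CC)CC[C@H]2OC1(C)C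
F4 | step 13 | (4R)-4-hydroxy-4-methylhex-5-ynal (open form of the lactol) | C#C[C@](C)(O)CCC=O
F5 | step 13 | (3R)-3-methylhept-6-en-1-yn-3-ol | C#C[C@](C)(O)CCC=C
F6 | step 13 | (8R)-8-hydroxy-8-methylbicyclo[3.3.0]oct-1-en-3-one, C5 epimers | O=C1C=C2[C@](C)(O)CCC2C1
F7 | step 13 | (8R)-8-hydroxy-4,8-dimethylbicyclo[3.3.0]oct-1-en-3-one, epimer mixture | O=C1C=C2[C@](C)(O)CCC2C1C
F8 | step 17 | tricyclic 2,2-dichlorocyclobutanone from 23 | CC[Si](CC)(CC)OC12C(Cl)(Cl)C(=O)C1[C@H]3[C@](C)(O[Si](C)(C)C(C)(C)C)CC[C@H]3C2(C)C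
F9 | step 17 | dechlorinated cyclobutanone | CC[Si](CC)(CC)OC12CC(=O)C1[C@H]3[C@](C)(O[Si](C)(C)C(C)(C)C)CC[C@H]3C2(C)C
F10 | step 17 | (1R,3aR,8aR)-1-(tert-butyldimethylsilyloxy)-1,4,4-trimethyloctahydroazulene-5,7-dione | O=C1CC(=O)C[C@@H]2[C@@H](CC[C@@]2(C)O[Si](C)(C)C(C)(C)C)C1(C)C
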